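**Plan**

- Retrosynthesis: remove the allyl groups; tie the C-2 carboxyl back to the neighbouring ring O–H as an aryl lactone; cut the ArCH(OH)–CH(OAr)(C=O) bond as an aldol between the lactone C-3 and 3,4-bis(allyloxy)benzaldehyde; cut the cinnamate C=C (malonate half-ester of protected (R)-danshensu plus an aldehyde) and the ArO–CH2 bond.
- Enabling feature: on the caffeoyl ring, O-4 carries the CH(CO2H) carbon and the free O-3–H is ortho to it. O-3, C-3, C-4, O-4, the α-carbon and the carboxyl carbon can therefore close a six-membered 2H-1,4-benzodioxin-2(3H)-one. This aryl lactone acidifies the CH2 between C=O and O-4, locks the enolate geometry, and masks one phenol and one acid at once.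
- Forward order: 4-O-alkylation of 3,4-dihydroxybenzaldehyde; Knoevenagel–Doebner chain joining with the danshensu half-ester; lactone closure; anti aldol with the second aldehyde; lactone opening; deallylation.
- Stereochemistry: the lactate centre comes from (R)-danshensu; the E-alkene from the decarboxylative condensation; the two new centres from the aldol. Their anti relation comes from the ring-locked E(O) enolate in a closed chair, and their absolute sense (2R,3R) from a chiral diazaborolidine controller.

Key step: step 7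

Assumption: (R)-3-(3,4-dihydroxyphenyl)lactic acid (danshensu) and enantiopure threo-N,N'-ditosyl-1,2-diphenylethane-1,2-diamine are taken as commercial; lactone locants follow 2,3-dihydro-1,4-benzodioxin numbering.

**Route**

Step 1
Reactants: 1 3,4-dihydroxybenzaldehyde; 2 tert-butyl bromoacetate
Product: 3 tert-butyl 2-(4-formyl-2-hydroxyphenoxy)acetate
Conditions: NaHCO3 (1.5 equiv), NaI (cat.), DMF, 40 °C
Reagents that add atoms: none
Why: Williamson ether synthesis in which the more acidic 4-OH (para to the formyl group) should be alkylated selectively under weak base, the tert-butyl ester resisting attack by the free 3-OH.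

Step 2
Reactants: 4 (R)-3-(3,4-dihydroxyphenyl)lactic acid
Product: 5 allyl (2R)-3-[3,4-bis(allyloxy)phenyl]-2-hydroxypropanoate
Conditions: allyl bromide (3.3 equiv), K2CO3 (3.5 equiv), DMF, rt, Ar
Reagents that add atoms: allyl bromide, C=CCBr
Why: Williamson O-alkylation of the carboxylate and both phenoxides; carbonate does not deprotonate the secondary alcohol or the α-C–H, so the stereocentre should be untouched.

Step 3
Reactants: 5 allyl (2R)-3-[3,4-bis(allyloxy)phenyl]-2-hydroxypropanoate; 6 Meldrum's acid (2,2-dimethyl-1,3-dioxane-4,6-dione)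
Product: 7 3-{[(2R)-1-(allyloxy)-3-[3,4-bis(allyloxy)phenyl]-1-oxopropan-2-yl]oxy}-3-oxopropanoic acid
Conditions: toluene, 95 °C
Reagents that add atoms: none
Why: thermal alcoholysis of Meldrum's acid with loss of acetone should give the malonic half-ester under neutral conditions that cannot epimerise the lactate centre.

Step 4
Reactants: 3 tert-butyl 2-(4-formyl-2-hydroxyphenoxy)acetate; 7 malonic half-ester of 5
Product: 8 allyl (2R)-3-[3,4-bis(allyloxy)phenyl]-2-{[(2E)-3-{4-[2-(tert-butoxy)-2-oxoethoxy]-3-hydroxyphenyl}prop-2-enoyl]oxy}propanoate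
Conditions: pyridine, piperidine (cat.), 60 °C
Reagents that add atoms: none
Why: Knoevenagel–Doebner condensation; the half-ester condenses with the aldehyde and decarboxylates to the (E)-cinnamate, and the reaction tolerates the free phenol.

Step 5
Reactants: 8 tert-butyl ester phenol
Product: 10 allyl (2R)-3-[3,4-bis(allyloxy)phenyl]-2-{[(2E)-3-(2-oxo-2,3-dihydro-1,4-benzodioxin-7-yl)prop-2-enoyl]oxy}propanoate, via carboxylic acid 9 (not isolated)
Conditions: TFA, CH2Cl2, 0 °C to rt; evaporate; DCC, CH2Cl2, 0 °C to rt; filter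
Reagents that add atoms: none
Why: acidolysis of the tert-butyl ester (loss of isobutene) followed by carbodiimide lactonisation (Steglich-type) by the ortho phenol should close the six-membered aryl lactone without aqueous base; allyl ethers and esters are inert to both reagents.

Step 6
Reactants: 1 3,4-dihydroxybenzaldehyde
Product: 11 3,4-bis(allyloxy)benzaldehyde
Conditions: allyl bromide (2.5 equiv), K2CO3 (3 equiv), DMF, 60 °C
Reagents that add atoms: allyl bromide, C=CCBr
Why: exhaustive Williamson O-allylation of both phenols.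

Step 7
Reactants: 10 benzodioxinone lactone; 11 3,4-bis(allyloxy)benzaldehyde
Product: 14 allyl (2R)-3-[3,4-bis(allyloxy)phenyl]-2-{[(2E)-3-{(3R)-3-[(R)-[3,4-bis(allyloxy)phenyl](hydroxy)methyl]-2-oxo-2,3-dihydro-1,4-benzodioxin-7-yl}prop-2-enoyl]oxy}propanoate, via boron enolate 12 (not isolated), via boron aldolate 13 (not isolated)
Conditions: threo-TsNHCH(Ph)CH(Ph)NHTs (1.3 equiv, the one enantiomer that leads to 14), BBr3, CH2Cl2, rt, volatiles removed [gives trans-2-bromo-4,5-diphenyl-1,3-ditosyl-1,3,2-diazaborolidine]; 10, Et3N (1.5 equiv), CH2Cl2, −78 °C; 11 (1.5 equiv), −78 °C; pH 7 buffer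
Reagents that add atoms: none
Why: Proposed new method: the bromoborane binds the lactone carbonyl and triethylamine removes a C-3 proton, the only acidic C–H of 10 (between an aryl-ester carbonyl and O-4 in a lactone; the lactate α-H is a hindered alkyl-ester C–H and the cinnamate has none), giving B–O enolate 12, which should add to 11 through a closed Zimmerman–Traxler chair with the aldehyde aryl group equatorial. The closest known reaction type is the reagent-controlled anti aldol of E(O) boron enolates of tert-butyl esters formed with this same chiral diazaborolidine, together with boron aldols of simple lactones; aryl lactones of the benzodioxinone type have not been used in it. No ring is closed: the six-membered 1,4-benzodioxin-2-one is a preformed template that stays intact here and is opened in step 8. The relative configuration follows from the ring, which holds O-4 trans to O–B across C-2=C-3 (an E(O) enolate that cannot isomerise), so the chair can give only the anti pair; the absolute configuration is set by the controller, whose N-sulfonyl aryl groups lie anti to the neighbouring phenyl groups so that only the aldehyde C–H fits beneath the pseudo-axial sulfonamide, and the route is written for the reagent enantiomer that joins the Re face of C-3 to the Si face of the aldehyde and gives (3R) at the ring carbon and (R) at the carbinol carbon. The step needs site-selective enolisation, 1,2-addition without ketene loss or β-lactone formation from the aryl ester, and survival of the base-sensitive adduct; these should be secured by the acidity gap, the covalent B–O bond at −78 °C, and a neutral, peroxide-free work-up.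

Step 8
Reactants: 14 β-hydroxy lactone
Product: 15 (2R,3R)-2-{2-hydroxy-4-[(1E)-3-{[(2R)-1-(allyloxy)-3-[3,4-bis(allyloxy)phenyl]-1-oxopropan-2-yl]oxy}-3-oxoprop-1-en-1-yl]phenoxy}-3-[3,4-bis(allyloxy)phenyl]-3-hydroxypropanoic acid
Conditions: NaHCO3 (aq), THF, 0 °C to rt; then 1 M HCl to pH 3, 0 °C
Reagents that add atoms: water, O
Why: hydrolysis of the aryl ester (acyl substitution with a phenoxide leaving group) should be far faster than attack on the alkyl cinnamate or allyl ester, and the weak base limits retro-aldol and C-2 epimerisation; no bond to a stereocentre is broken, and the phenol and the acid are freed together.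

Step 9
Reactants: 15 penta-allyl seco acid
Product: 16 (2R,3R)-2-{4-[(1E)-3-{[(1R)-1-carboxy-2-(3,4-dihydroxyphenyl)ethyl]oxy}-3-oxoprop-1-en-1-yl]-2-hydroxyphenoxy}-3-(3,4-dihydroxyphenyl)-3-hydroxypropanoic acid
Conditions: Pd(PPh3)4 (10 mol %), morpholine (12 equiv), THF, rt, Ar; 1 M HCl work-up; reversed-phase chromatography
Reagents that add atoms: none
Why: Tsuji–Trost-type deallylation; Pd(0) ionises the four aryl allyl ethers and the allyl ester to π-allyl complexes that morpholine traps, under near-neutral conditions that should leave the cinnamate, the benzylic alcohol and all three stereocentres untouched.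

**Compound list**

1 | 3,4-dihydroxybenzaldehyde | O=Cc1ccc(O)c(O)c1 | starting material
2 | tert-butyl bromoacetate | CC(C)(C)OC(=O)CBr | starting material
3 | tert-butyl 2-(4-formyl-2-hydroxyphenoxy)acetate | CC(C)(C)OC(=O)COc1ccc(C=O)cc1O | intermediate
4 | (R)-3-(3,4-dihydroxyphenyl)lactic acid (danshensu) | O[C@H](Cc1ccc(O)c(O)c1)C(=O)O | starting material
5 | allyl (2R)-3-[3,4-bis(allyloxy)phenyl]-2-hydroxypropanoate | O[C@H](Cc1ccc(OCC=C)c(OCC=C)c1)C(=O)OCC=C | intermediate
6 | Meldrum's acid | CC1(C)OC(=O)CC(=O)O1 | starting material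
7 | 3-{[(2R)-1-(allyloxy)-3-[3,4-bis(allyloxy)phenyl]-1-oxopropan-2-yl]oxy}-3-oxopropanoic acid | OC(=O)CC(=O)O[C@H](Cc1ccc(OCC=C)c(OCC=C)c1)C(=O)OCC=C | intermediate
8 | allyl (2R)-3-[3,4-bis(allyloxy)phenyl]-2-{[(2E)-3-{4-[2-(tert-butoxy)-2-oxoethoxy]-3-hydroxyphenyl}prop-2-enoyl]oxy}propanoate | CC(C)(C)OC(=O)COc1ccc(/C=C/C(=O)O[C@H](Cc2ccc(OCC=C)c(OCC=C)c2)C(=O)OCC=C)cc1O | intermediate
9 | 2-{2-hydroxy-4-[(1E)-3-{[(2R)-1-(allyloxy)-3-[3,4-bis(allyloxy)phenyl]-1-oxopropan-2-yl]oxy}-3-oxoprop-1-en-1-yl]phenoxy}acetic acid | OC(=O)COc1ccc(/C=C/C(=O)O[C@H](Cc2ccc(OCC=C)c(OCC=C)c2)C(=O)OCC=C)cc1O | intermediate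
10 | allyl (2R)-3-[3,4-bis(allyloxy)phenyl]-2-{[(2E)-3-(2-oxo-2,3-dihydro-1,4-benzodioxin-7-yl)prop-2-enoyl]oxy}propanoate | O=C1COc2ccc(/C=C/C(=O)O[C@H](Cc3ccc(OCC=C)c(OCC=C)c3)C(=O)OCC=C)cc2O1 | intermediate
11 | 3,4-bis(allyloxy)benzaldehyde | O=Cc1ccc(OCC=C)c(OCC=C)c1 | intermediate
12 | boron enolate of 10: O-(trans-4,5-diphenyl-1,3-ditosyl-1,3,2-diazaborolidin-2-yl) enolate at C-2 of the 1,4-benzodioxin ring (C-2=C-3); configuration of the controller not encoded in the SMILES of 12 and 13 | O=C(/C=C/c1ccc2OC=C(OB3N(S(=O)(=O)c4ccc(C)cc4)C(c4ccccc4)C(c4ccccc4)N3S(=O)(=O)c3ccc(C)cc3)Oc2c1)O[C@H](Cc1ccc(OCC=C)c(OCC=C)c1)C(=O)OCC=C | intermediate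
13 | boron aldolate: 14 with its carbinol oxygen bound to the trans-4,5-diphenyl-1,3-ditosyl-1,3,2-diazaborolidin-2-yl group | O=C(/C=C/c1ccc2O[C@H]([C@H](OB3N(S(=O)(=O)c4ccc(C)cc4)C(c4ccccc4)C(c4ccccc4)N3S(=O)(=O)c3ccc(C)cc3)c3ccc(OCC=C)c(OCC=C)c3)C(=O)Oc2c1)O[C@H](Cc1ccc(OCC=C)c(OCC=C)c1)C(=O)OCC=C | intermediate
14 | allyl (2R)-3-[3,4-bis(allyloxy)phenyl]-2-{[(2E)-3-{(3R)-3-[(R)-[3,4-bis(allyloxy)phenyl](hydroxy)methyl]-2-oxo-2,3-dihydro-1,4-benzodioxin-7-yl}prop-2-enoyl]oxy}propanoate | O=C(/C=C/c1ccc2O[C@H]([C@H](O)c3ccc(OCC=C)c(OCC=C)c3)C(=O)Oc2c1)O[C@H](Cc1ccc(OCC=C)c(OCC=C)c1)C(=O)OCC=C | intermediate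
15 | (2R,3R)-2-{2-hydroxy-4-[(1E)-3-{[(2R)-1-(allyloxy)-3-[3,4-bis(allyloxy)phenyl]-1-oxopropan-2-yl]oxy}-3-oxoprop-1-en-1-yl]phenoxy}-3-[3,4-bis(allyloxy)phenyl]-3-hydroxypropanoic acid | O=C(/C=C/c1ccc(O[C@@H](C(=O)O)[C@H](O)c2ccc(OCC=C)c(OCC=C)c2)c(O)c1)O[C@H](Cc1ccc(OCC=C)c(OCC=C)c1)C(=O)OCC=C | intermediate
16 | (2R,3R)-2-{4-[(1E)-3-{[(1R)-1-carboxy-2-(3,4-dihydroxyphenyl)ethyl]oxy}-3-oxoprop-1-en-1-yl]-2-hydroxyphenoxy}-3-(3,4-dihydroxyphenyl)-3-hydroxypropanoic acid | O=C(/C=C/c1ccc(O[C@@H](C(=O)O)[C@H](O)c2ccc(O)c(O)c2)c(O)c1)O[C@H](Cc1ccc(O)c(O)c1)C(=O)O | target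

**Summary and risks**

Total step count: 9. Longest linear sequence: 7 steps (4 → 5 → 7 → 8 → 10 → 14 → 15 → 16; steps 2, 3, 4, 5, 7, 8, 9).

Steps most likely to fail:

1. Step 7. The process at risk is poor facial discrimination: the flat, tied-back aryloxy part of the lactone enolate offers less bulk to the sulfonyl groups than the tert-butoxy group of the known cases. Incomplete enolisation is a second risk if the boron reagent is held by the other carbonyl groups. The fallback uses known chemistry and takes absolute control from the lactate centre already present instead of from the reagent. It sets out from 10. Soft enolisation with dibutylboron triflate and iPr2NEt (CH2Cl2, −78 °C) gives the dibutylboron enolate F1. With 11, through the same ring-locked closed chair, this should give only the two anti adducts, the (3R, carbinol R) dibutylboron aldolate F2 and the (3S, carbinol S) dibutylboron aldolate F3. Peroxide-free pH 7 work-up frees 14 and its (3S, carbinol S) lactone diastereomer F4. These are diastereomers because of the (R)-lactate unit and are separated by preparative HPLC, so the fallback comes back to the route at 14.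

2. Step 8. The processes at risk are base-induced retro-aldol cleavage or epimerisation at C-3 of the β-hydroxy aryl lactone before the ring opens, and competing saponification of the allyl ester. The fallback replaces basic hydrolysis by acid-catalysed alcoholysis. It sets out from 14. Allyl alcohol with catalytic pyridinium p-toluenesulfonate at 40 °C should open the lactone to the hexa-allyl seco ester F5. Pd(PPh3)4 and morpholine as in step 9 then remove six allyl groups, and the fallback comes back to the route at 16.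

3. Step 4. The processes at risk are slow condensation of the electron-rich aldehyde, which gives time for epimerisation of the acyloxy-ester centre in hot amine base, and incomplete decarboxylation. The fallback changes the olefination to a Horner–Wadsworth–Emmons reaction. It sets out from 5. Esterification with diethylphosphonoacetic acid (DCC, cat. DMAP, CH2Cl2) gives the phosphonoacetate F6. Olefination of 3 with F6 under mild LiCl/DBU conditions (2.2 equiv DBU to cover the phenol, MeCN, 0 °C to rt) should give the (E)-cinnamate, and the fallback comes back to the route at 8.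

**Further compounds**

F1 | step 7 | dibutylboron enolate of 10 | O=C(/C=C/c1ccc2OC=C(OB(CCCC)CCCC)Oc2c1)O[C@H](Cc1ccc(OCC=C)c(OCC=C)c1)C(=O)OCC=C
F2 | step 7 | (3R, carbinol R) dibutylboron aldolate | O=C(/C=C/c1ccc2O[C@H]([C@H](OB(CCCC)CCCC)c3ccc(OCC=C)c(OCC=C)c3)C(=O)Oc2c1)O[C@H](Cc1ccc(OCC=C)c(OCC=C)c1)C(=O)OCC=C
F3 | step 7 | (3S, carbinol S) dibutylboron aldolate | O=C(/C=C/c1ccc2O[C@@H]([C@@H](OB(CCCC)CCCC)c3ccc(OCC=C)c(OCC=C)c3)C(=O)Oc2c1)O[C@H](Cc1ccc(OCC=C)c(OCC=C)c1)C(=O)OCC=C
F4 | step 7 | (3S, carbinol S) lactone diastereomer of 14 | O=C(/C=C/c1ccc2O[C@@H]([C@@H](O)c3ccc(OCC=C)c(OCC=C)c3)C(=O)Oc2c1)O[C@H](Cc1ccc(OCC=C)c(OCC=C)c1)C(=O)OCC=C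
F5 | step 8 | hexa-allyl seco ester (allyl ester of 15) | O=C(/C=C/c1ccc(O[C@@H](C(=O)OCC=C)[C@H](O)c2ccc(OCC=C)c(OCC=C)c2)c(O)c1)O[C@H](Cc1ccc(OCC=C)c(OCC=C)c1)C(=O)OCC=C
F6 | step 4 | allyl (2R)-3-[3,4-bis(allyloxy)phenyl]-2-{[2-(diethoxyphosphoryl)acetyl]oxy}propanoate | CCOP(=O)(OCC)CC(=O)O[C@H](Cc1ccc(OCC=C)c(OCC=C)c1)C(=O)OCC=C
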